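**Plan**

- Labels: ring A is the benzoate ring (C1 CO2CH3, C2 O-prenyl, C4 CH3, C6 O-aryl); ring B carries the ether oxygen on C1', CH2OH on C2', OCH3 on C4' and O-prenyl on C6'. Prenyl = 3-methylbut-2-en-1-yl.
- Retrosynthesis: the O–Si bond, the C1–CO2CH3 bond (back to C1–Br), the C6'–O–prenyl bond, the C1'=C2' unsaturation and the C4'–OCH3 bond are removed in turn. Ring B is then cut at C1'–C2' and C4'–C5'.
- Enabling feature: ring B is a resorcinol (oxygens on C4' and C6') with the diaryl ether oxygen on C1' next to C6' and a one-carbon branch on C2'. This is the pattern of a 4-aryloxy-5-(oxymethyl)cyclohexane-1,3-dione, which divides into an aryloxyacetone (O–C1'–C6'(=O)–C5') and a 4-oxybut-2-enoate (C2'–C3'–C4').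
- Forward: ring A is bought as 3,5-dimethoxytoluene and given a bromine at C1 (stand-in for the ester), one prenyl ether and an acetonyl ether. Ring B is then grown on that oxygen by Michael–Claisen annulation, methylated, aromatised and prenylated. The bromide becomes the ester last, followed by desilylation.
- Stereochemistry: the target has no stereocentre. The two sp3 centres formed in the annulation (C1', C2') are uncontrolled and vanish on aromatisation, as does the E geometry of the enoate.

Key step: step 6

Assumption: compounds 12–16 and F2–F5 are racemic diastereomer mixtures (or racemates), so their SMILES carry no stereodescriptors. TBS = tert-butyldimethylsilyl.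

**Route**

Step 1
Reactants: 1 3,5-dimethoxytoluene
Product: 3 2-bromo-1,3-dimethoxy-5-methylbenzene, via aryllithium 2 (not isolated)
Conditions: n-BuLi, THF, 0 °C → rt; then BrCH2CH2Br, −78 °C → rt
Reagents that add atoms: 1,2-dibromoethane, BrCCBr
Why: Directed ortho-metalation takes place at the ring carbon flanked by both methoxy groups (most acidic, doubly coordinated), and the aryllithium 2 takes bromine from 1,2-dibromoethane with loss of ethene.

Step 2
Reactants: 3 2-bromo-1,3-dimethoxy-5-methylbenzene
Product: 4 2-bromo-5-methylbenzene-1,3-diol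
Conditions: BBr3, CH2Cl2, −78 °C → rt; then H2O
Reagents that add atoms: none
Why: BBr3 cleaves aryl methyl ethers by O–B complexation and SN2 attack of bromide on methyl, and leaves the aryl bromide and the ring methyl group untouched.

Step 3
Reactants: 4 2-bromo-5-methylbenzene-1,3-diol; 5 prenyl bromide (1.0 equiv)
Product: 6 2-bromo-5-methyl-3-(prenyloxy)phenol
Conditions: K2CO3 (1.0 equiv), acetone, rt
Reagents that add atoms: none
Why: Williamson mono-etherification of a symmetric bis-phenol with one equivalent of allylic bromide should give the mono-ether as the main product, separable from di-ether and from unreacted 4 (to be recycled), with O-alkylation favoured under K2CO3 in acetone.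

Step 4
Reactants: 6 2-bromo-5-methyl-3-(prenyloxy)phenol; 7 chloroacetone
Product: 8 1-[2-bromo-5-methyl-3-(prenyloxy)phenoxy]propan-2-one
Conditions: K2CO3, KI (cat.), acetone, reflux
Reagents that add atoms: none
Why: Williamson alkylation of the remaining phenoxide with an α-chloro ketone, helped by in situ Finkelstein exchange, is the standard route to aryloxyacetones.

Step 5
Reactants: 9 (tert-butyldimethylsilyloxy)acetaldehyde; 10 methyl (triphenylphosphoranylidene)acetate
Product: 11 methyl (E)-4-(tert-butyldimethylsilyloxy)but-2-enoate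
Conditions: CH2Cl2, rt
Reagents that add atoms: none
Why: Wittig olefination with a stabilised ylide gives the E-enoate selectively.

Step 6
Reactants: 8 1-[2-bromo-5-methyl-3-(prenyloxy)phenoxy]propan-2-one; 11 methyl (E)-4-(tert-butyldimethylsilyloxy)but-2-enoate
Product: 13 4-[2-bromo-5-methyl-3-(prenyloxy)phenoxy]-5-(tert-butyldimethylsilyloxymethyl)cyclohexane-1,3-dione (racemic diastereomer mixture), via Michael adduct 12 (not isolated)
Conditions: KOtBu (2.2 equiv), THF, −10 °C; add 8, then 11; → rt; then 1 M HCl, 0 °C (to pH 3–4)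
Reagents that add atoms: none
Why: Proposed new method: the closest known reaction type is the consecutive Michael–Claisen annulation of alkyl-substituted acetones with enoates under KOtBu, extended here to an aryloxyacetone, whose oxygen-bearing CH2 is the more acidic α-position, so that the favoured enolate at C1' adds to the β-carbon of 11 and forms the C1'–C2' bond. Proton transfer within adduct 12 moves the charge to the methyl ketone, whose enolate attacks the ester carbonyl in a 6-exo-trig acyl substitution (C5'–C4' bond), expels methoxide and closes ring B as the cyclohexane-1,3-dione. Deprotonation of the dione to its stabilised enolate makes the sequence irreversible and draws the reversible conjugate addition forward. The new stereocentres at C1' and C2' have no controlling element and need none, since 13 is carried on as a diastereomer mixture and both centres become sp2 on aromatisation. The selectivity needed is the site of enolisation and of ring closure: the aryloxy group secures the first by acidifying C1'–H, and the second follows because after the Michael step only the methyl group can reach the ester through a six-membered transition state. Bromine at C1 of ring A, in place of the ester, removes the competing attack of the enolate on an ortho carbonyl.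

Step 7
Reactants: 13 4-[2-bromo-5-methyl-3-(prenyloxy)phenoxy]-5-(tert-butyldimethylsilyloxymethyl)cyclohexane-1,3-dione
Product: 14 6-[2-bromo-5-methyl-3-(prenyloxy)phenoxy]-5-(tert-butyldimethylsilyloxymethyl)-3-methoxycyclohex-2-en-1-one (methoxy on C4', ketone at C6')
Conditions: Me2SO4, K2CO3, acetone, rt
Reagents that add atoms: dimethyl sulfate, COS(=O)(=O)OC
Why: The hard electrophile dimethyl sulfate O-alkylates the dione enolate, and the oxygen on C4' (flanked by CH2 groups only) should react in preference to the oxygen on C6', which is screened and made less nucleophilic by the aryloxy-bearing C1'; the acid-free conditions spare the silyl and prenyl ethers, and the regioisomer should be separable by chromatography.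

Step 8
Reactants: 14 6-[2-bromo-5-methyl-3-(prenyloxy)phenoxy]-5-(tert-butyldimethylsilyloxymethyl)-3-methoxycyclohex-2-en-1-one
Product: 18 2-[2-bromo-5-methyl-3-(prenyloxy)phenoxy]-3-(tert-butyldimethylsilyloxymethyl)-5-methoxyphenol, via selenide 15 (not isolated), via selenoxide 16 (not isolated), via dienone 17 (not isolated)
Conditions: LiN(iPr)2, THF, −78 °C; PhSeBr, −78 °C; then H2O2 (30% aq.), pyridine, CH2Cl2, 0 °C → rt
Reagents that add atoms: none
Why: Kinetic deprotonation of the vinylogous ester occurs at the α' carbon C1' (further acidified by the aryloxy group), selenenylation anti to the C2' substituent places selenium cis to the C2' hydrogen (15), and oxidation to selenoxide 16 followed by syn-elimination across C1'–C2' gives dienone 17, which tautomerises to the phenol; this enolate selenenylation/selenoxide elimination is an established way from 3-alkoxycyclohexenones to resorcinol monoethers.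

Step 9
Reactants: 18 2-[2-bromo-5-methyl-3-(prenyloxy)phenoxy]-3-(tert-butyldimethylsilyloxymethyl)-5-methoxyphenol; 5 prenyl bromide
Product: 19 2-bromo-1-[2-(tert-butyldimethylsilyloxymethyl)-4-methoxy-6-(prenyloxy)phenoxy]-5-methyl-3-(prenyloxy)benzene
Conditions: K2CO3, DMF, rt
Reagents that add atoms: none
Why: Williamson O-prenylation of the only free phenol (C6'–OH); the silyl ether, the aryl bromide and the existing prenyl ether are inert to K2CO3 in DMF.

Step 10
Reactants: 19 2-bromo-1-[2-(tert-butyldimethylsilyloxymethyl)-4-methoxy-6-(prenyloxy)phenoxy]-5-methyl-3-(prenyloxy)benzene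
Product: 21 methyl 2-[2-(tert-butyldimethylsilyloxymethyl)-4-methoxy-6-(prenyloxy)phenoxy]-4-methyl-6-(prenyloxy)benzoate, via aryllithium 20 (not isolated)
Conditions: n-BuLi, THF, −78 °C; then cannulate into ClCO2Me (excess), THF, −78 °C → rt
Reagents that add atoms: methyl chloroformate, COC(=O)Cl
Why: Bromine–lithium exchange at −78 °C outruns deprotonation of the allylic ethers, aryllithium 20 is stabilised by its two ortho oxygens, and acylation by inverse addition to excess chloroformate should stop at the hindered ester.

Step 11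
Reactants: 21 methyl 2-[2-(tert-butyldimethylsilyloxymethyl)-4-methoxy-6-(prenyloxy)phenoxy]-4-methyl-6-(prenyloxy)benzoate
Product: 22 methyl 2-[2-(hydroxymethyl)-4-methoxy-6-(prenyloxy)phenoxy]-4-methyl-6-(prenyloxy)benzoate (CNP0561346.0)
Conditions: Bu4NF, AcOH, THF, 0 °C → rt
Reagents that add atoms: none
Why: Fluoride cleaves the primary silyl ether, and the acetic acid buffer keeps alkoxide away from the methyl ester and the aryl prenyl ethers.

**Compound list**

1 | 3,5-dimethoxytoluene | COc1cc(C)cc(OC)c1 | starting material
2 | (2,6-dimethoxy-4-methylphenyl)lithium | [Li]c1c(OC)cc(C)cc1OC | intermediate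
3 | 2-bromo-1,3-dimethoxy-5-methylbenzene | COc1cc(C)cc(OC)c1Br | intermediate
4 | 2-bromo-5-methylbenzene-1,3-diol | Cc1cc(O)c(Br)c(O)c1 | intermediate
5 | prenyl bromide (1-bromo-3-methylbut-2-ene) | CC(C)=CCBr | starting material
6 | 2-bromo-5-methyl-3-(prenyloxy)phenol | Cc1cc(O)c(Br)c(OCC=C(C)C)c1 | intermediate
7 | chloroacetone | CC(=O)CCl | starting material
8 | 1-[2-bromo-5-methyl-3-(prenyloxy)phenoxy]propan-2-one | CC(=O)COc1cc(C)cc(OCC=C(C)C)c1Br | intermediate
9 | (tert-butyldimethylsilyloxy)acetaldehyde | CC(C)(C)[Si](C)(C)OCC=O | starting material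
10 | methyl (triphenylphosphoranylidene)acetate | COC(=O)C=P(c1ccccc1)(c1ccccc1)c1ccccc1 | starting material
11 | methyl (E)-4-(tert-butyldimethylsilyloxy)but-2-enoate | COC(=O)/C=C/CO[Si](C)(C)C(C)(C)C | intermediate
12 | methyl 4-[2-bromo-5-methyl-3-(prenyloxy)phenoxy]-3-(tert-butyldimethylsilyloxymethyl)-5-oxohexanoate | COC(=O)CC(CO[Si](C)(C)C(C)(C)C)C(Oc1cc(C)cc(OCC=C(C)C)c1Br)C(C)=O | intermediate
13 | 4-[2-bromo-5-methyl-3-(prenyloxy)phenoxy]-5-(tert-butyldimethylsilyloxymethyl)cyclohexane-1,3-dione | O=C1CC(=O)C(Oc2cc(C)cc(OCC=C(C)C)c2Br)C(CO[Si](C)(C)C(C)(C)C)C1 | intermediate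
14 | 6-[2-bromo-5-methyl-3-(prenyloxy)phenoxy]-5-(tert-butyldimethylsilyloxymethyl)-3-methoxycyclohex-2-en-1-one | COC1=CC(=O)C(Oc2cc(C)cc(OCC=C(C)C)c2Br)C(CO[Si](C)(C)C(C)(C)C)C1 | intermediate
15 | 6-[2-bromo-5-methyl-3-(prenyloxy)phenoxy]-5-(tert-butyldimethylsilyloxymethyl)-3-methoxy-6-(phenylselanyl)cyclohex-2-en-1-one | COC1=CC(=O)C([Se]c2ccccc2)(Oc2cc(C)cc(OCC=C(C)C)c2Br)C(CO[Si](C)(C)C(C)(C)C)C1 | intermediate
16 | 6-[2-bromo-5-methyl-3-(prenyloxy)phenoxy]-5-(tert-butyldimethylsilyloxymethyl)-3-methoxy-6-(phenylseleninyl)cyclohex-2-en-1-one | COC1=CC(=O)C([Se](=O)c2ccccc2)(Oc2cc(C)cc(OCC=C(C)C)c2Br)C(CO[Si](C)(C)C(C)(C)C)C1 | intermediate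
17 | 2-[2-bromo-5-methyl-3-(prenyloxy)phenoxy]-3-(tert-butyldimethylsilyloxymethyl)-5-methoxycyclohexa-2,5-dien-1-one | COC1=CC(=O)C(Oc2cc(C)cc(OCC=C(C)C)c2Br)=C(CO[Si](C)(C)C(C)(C)C)C1 | intermediate
18 | 2-[2-bromo-5-methyl-3-(prenyloxy)phenoxy]-3-(tert-butyldimethylsilyloxymethyl)-5-methoxyphenol | COc1cc(O)c(Oc2cc(C)cc(OCC=C(C)C)c2Br)c(CO[Si](C)(C)C(C)(C)C)c1 | intermediate
19 | 2-bromo-1-[2-(tert-butyldimethylsilyloxymethyl)-4-methoxy-6-(prenyloxy)phenoxy]-5-methyl-3-(prenyloxy)benzene | COc1cc(OCC=C(C)C)c(Oc2cc(C)cc(OCC=C(C)C)c2Br)c(CO[Si](C)(C)C(C)(C)C)c1 | intermediate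
20 | {2-[2-(tert-butyldimethylsilyloxymethyl)-4-methoxy-6-(prenyloxy)phenoxy]-4-methyl-6-(prenyloxy)phenyl}lithium | COc1cc(OCC=C(C)C)c(Oc2cc(C)cc(OCC=C(C)C)c2[Li])c(CO[Si](C)(C)C(C)(C)C)c1 | intermediate
21 | methyl 2-[2-(tert-butyldimethylsilyloxymethyl)-4-methoxy-6-(prenyloxy)phenoxy]-4-methyl-6-(prenyloxy)benzoate | COC(=O)c1c(OCC=C(C)C)cc(C)cc1Oc1c(CO[Si](C)(C)C(C)(C)C)cc(OC)cc1OCC=C(C)C | intermediate
22 | methyl 2-[2-(hydroxymethyl)-4-methoxy-6-(prenyloxy)phenoxy]-4-methyl-6-(prenyloxy)benzoate (CNP0561346.0) | COC(=O)c1c(OCC=C(C)C)cc(C)cc1Oc1c(CO)cc(OC)cc1OCC=C(C)C | target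

**Count and risks**

Total step count: 11. Longest linear sequence: 10 steps (steps 1–4 and 6–11); step 5 is a one-step side branch.

Steps most likely to fail:

1. Step 6. The ketone may enolise or add at the methyl side, or KOtBu may isomerise enoate 11 by γ-deprotonation before conjugate addition. Fallback: the C1'–O bond would be made after the ring instead of before, setting out from enoate 11 and phenol 6. Acetone and 11 with KOtBu in THF (the established Michael–Claisen annulation of acetone itself) would give 5-(tert-butyldimethylsilyloxymethyl)cyclohexane-1,3-dione F1, which is symmetrical. Its O-methylation (Me2SO4, K2CO3, acetone) can therefore give only one enol ether, 5-(tert-butyldimethylsilyloxymethyl)-3-methoxycyclohex-2-en-1-one F2. Kinetic enolate formation (LiN(iPr)2, THF, −78 °C) and bromination with N-bromosuccinimide would give 6-bromo-5-(tert-butyldimethylsilyloxymethyl)-3-methoxycyclohex-2-en-1-one F3. Williamson displacement of the α-bromide by the phenoxide of 6 (K2CO3, DMF, rt) comes back to the route at 14, with the position of the methyl ether fixed by construction.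

2. Step 7. Alkylation may occur at the wrong oxygen of the ambident dione enolate, or at carbon C5'. Fallback: the enol ether would be formed under thermodynamic instead of kinetic control, setting out from dione 13. Camphorsulfonic acid (cat.) in MeOH at rt equilibrates the two enol ethers towards the less congested one and removes the silyl group in the same operation, giving 6-[2-bromo-5-methyl-3-(prenyloxy)phenoxy]-5-(hydroxymethyl)-3-methoxycyclohex-2-en-1-one F4. Re-silylation (tert-butyldimethylsilyl chloride, imidazole, DMF) comes back to the route at 14, and recovered regioisomer can be equilibrated again.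

3. Step 8. Selenenylation at the congested, fully substituted C1' may stall or occur on the face that leaves no syn hydrogen on C2', and the peroxide may attack the prenyl alkenes. Fallback: a Saegusa–Ito dehydrogenation, setting out from 14. LiN(iPr)2 then Me3SiCl (THF, −78 °C) would give the trimethylsilyl dienol ether 2-[2-bromo-5-methyl-3-(prenyloxy)phenoxy]-3-(tert-butyldimethylsilyloxymethyl)-5-methoxy-1-(trimethylsilyloxy)cyclohexa-1,5-diene F5. Stoichiometric Pd(OAc)2 (divalent palladium) in MeCN at rt would then effect β-hydride elimination from C2' through a palladium enolate. This gives dienone 17 and, after tautomerisation, comes back to the route at phenol 18 without any peroxide.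

**Further compounds**

F1 | step 6 | 5-(tert-butyldimethylsilyloxymethyl)cyclohexane-1,3-dione | O=C1CC(=O)CC(CO[Si](C)(C)C(C)(C)C)C1
F2 | step 6 | 5-(tert-butyldimethylsilyloxymethyl)-3-methoxycyclohex-2-en-1-one | COC1=CC(=O)CC(CO[Si](C)(C)C(C)(C)C)C1
F3 | step 6 | 6-bromo-5-(tert-butyldimethylsilyloxymethyl)-3-methoxycyclohex-2-en-1-one | COC1=CC(=O)C(Br)C(CO[Si](C)(C)C(C)(C)C)C1
F4 | step 7 | 6-[2-bromo-5-methyl-3-(prenyloxy)phenoxy]-5-(hydroxymethyl)-3-methoxycyclohex-2-en-1-one | COC1=CC(=O)C(Oc2cc(C)cc(OCC=C(C)C)c2Br)C(CO)C1
F5 | step 8 | 2-[2-bromo-5-methyl-3-(prenyloxy)phenoxy]-3-(tert-butyldimethylsilyloxymethyl)-5-methoxy-1-(trimethylsilyloxy)cyclohexa-1,5-diene | COC1=CC(O[Si](C)(C)C)=C(Oc2cc(C)cc(OCC=C(C)C)c2Br)C(CO[Si](C)(C)C(C)(C)C)C1
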